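The vessel is closed, stirred and held at one temperature, and substrate is the one species charged, so I keep the books in it as the limiting reagent.

| flask | substrate | time |
|---|---|---|
| north-east | 80.0 mM |  |
| south-west | 160 mM |  |
| north | 80.0 mM | 140 min |

| run | time / min | [target] / mM |
|---|---|---|
| north-east run | 10 | 8.3 |
| north-east run | 21 | 15.4 |
| north-east run | 31 | 23.2 |
| north-east run | 41 | 27.8 |
| north-east run | 51 | 34.0 |
| north-east run | 62 | 38.3 |
| north-east run | 72 | 43.1 |
| south-west run | 10 | 17.5 |
| south-west run | 21 | 31.6 |
| south-west run | 31 | 44.0 |
| south-west run | 41 | 55.2 |
| south-west run | 51 | 65.1 |
| south-west run | 62 | 74.4 |
| south-west run | 72 | 83.2 |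

(standard deviation of a reading: 0.8 mM)

- Overall: substrate -> target.
- Constant volume, constant temperature.
- An order is taken over about fifteen percent of the charge, up and down.

* the exponent of [substrate] in the starting rate at the charge of the north-east run (at the point where two percent of the substrate have become target) (one fixed amount of target, the same in the runs compared)
* target in the north run at 140 min, as a share of the substrate charged

In the north-east run the opening entry is 80.0 mM of substrate. At 72 min the entry c(target) reads 43.1 mM, which leaves 36.9 mM not booked as target. That gives 0.0107 min⁻¹, my ledger constant: the logarithm of the charge over the unbooked amount, per minute of run.

The south-west run, at twice the charge, closes its last entry at 0.0102 min⁻¹, lower than the north-east run. A ledger constant that stays put when the charge changes means an exponent of one. Mine reads 0.924, a reading over the whole run, not at the start.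

The north run has the north-east charge, so I close its books at 140 min with the same constant: 77.8 % of the charge as target, with 17.8 mM unbooked. The constant also puts half of a charge into target at 64.5 min.

The forecast gives an exponent of 0.97 and a share of 77 %, holding that “The runs look close to first order”. Its exponent stands above my reading and its share below mine.

The flask gives an exponent of 1.0 and, in the north run at 140 min, 74.7 % of the charge as target, 3.1 percentage points under my share.

    substrate → target (0.009480 min⁻¹)
    2 substrate → side product (0.01164 M⁻¹ min⁻¹)
    substrate → target (0.001818 min⁻¹)

On the south-west run, my 64.5 min stands against a simulated 69.4 min for target to reach half of the charge; the north-east run took 65.2 min. The ledger constant lumps together what feeds target, and the slower step to target, at 0.00182 min⁻¹, is a real entry. The north run reaches 74.7 % with that conversion and 68.6 % without it, so it supplies 6 points of the share.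

The readings were computed on assumed constants; the scatter is artificial.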